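Whatever target stays dissolved is left over for the reagent in the reaction phase to attack, so I reckon what share of the reacted starting material stays target.

    reagent in the reaction phase ⇌ reagent in the second phase, rate k1*([reagent in the reaction phase] - [reagent in the second phase]/K1) per volume of the first phase (K1 = 1.2, k1 = 0.0065 min⁻¹)
    starting material + reagent in the reaction phase → target (k2 = 0.018 M⁻¹ min⁻¹)
    reagent in the reaction phase + target → over-reacted product (k3 = 0.083 M⁻¹ min⁻¹)
    2 reagent in the reaction phase → homo dimer (k4 = 0.021 M⁻¹ min⁻¹)
    reagent in the reaction phase → decomposed reagent (k5 = 4.4 × 10⁻⁴ min⁻¹)
    crystals ⇌ target, rate k6*(cs6 - [target]) while solid is left; crystals form when [target] > cs6 (cs6 = 1.9 mM, k6 = 0.016 min⁻¹)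

starting material 0.10 M; reagent in the second phase 0.300 M; time 40 h; volume of the second phase over the first 1.0

- the target and crystals together standing at 40 h, as a percentage of the starting material charged
- the change that raises the amount of target and crystals together at 40 h, in percent of the starting material charged most ("none" if none brings more than 2 percentage points) (red / green / grey / violet / none)
- amount of target and crystals together at 40 h, in percent of the starting material charged, after green

- red: doubling the amount of reagent in the second phase, all else as stated
- green: doubling the transfer coefficient of step 1, all else as stated
- grey: doubling the solubility in step 6, all else as stated
- violet: doubling the dissolution coefficient of step 6, all else as stated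

- target is meant together with its crystals
- for a step with 2 of a species take k times the square, and two of it per event
- in the second phase: reagent in the second phase; everything else is in the first
- charges count per volume of the first phase; a concentration in a rate is the amount of a species over the volume of its own phase; every rate counts per litre of the first phase
- solid, in amounts per volume of the solution: crystals
- run time (flask): 40 h

- Crystals take up dissolved target on a time of 62.5 min, far shorter than the run of 40 h, so I set crystal uptake equal to the net making of target. Then c(target) stands above the solubility by that net rate over the dissolution coefficient.
- I take mid-run values, which are my own choice: c(starting material) = 0.0500 M, and c(reagent in the reaction phase) = 0.0682 M, half of what transfer equilibrium between the equal phases gives.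
- Two numbers follow at these values. The solubility loss 0.175 is the over-reaction rate constant times the solubility, over the target-forming rate constant times c(starting material). The crystal loss 0.354 is the over-reaction rate constant times c(reagent in the reaction phase), over the dissolution coefficient.
- The kept share, target standing per starting material reacted, is one minus the solubility loss, over one plus the crystal loss: 0.609. I stop at this share and reckon no conversion, so I commit to no figure for the yield.
- Violet halves the crystal loss and lifts the kept share to 0.701.
- Grey doubles the solubility loss and gives 0.480.
- Red doubles the crystal loss and gives 0.483, so conversion must rise by a factor of 1.26 merely to break even.
- Green leaves my share unchanged, since the transfer half-time of 58.2 min is far below the run of 40 h. I expect it to bring little. Violet's share is the highest of these.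
- The forecast gives 47% (40% to 54%), 46% after green (38% to 53%), and violet as the best change, saying that faster crystallisation “directly reduces that exposure”. It names the same change as I do.
- The flask gives 50.0%, and 48.8% after green. The changes bring −3 percentage points for red, −1.3 points for green, −9.3 points for grey and 5.6 points for violet, so violet is best.
- With 24.7% over-reacted product at 40.0 h, the flask's kept share reads 0.670, against my 0.609.
- The neighbour flask holds 0.060 M of starting material and all else as before. The same reckoning raises the solubility loss and, with the crystal loss unchanged, gives a kept share of 0.523, lower than 0.609. That neighbour flask stands at 44.1% target and crystals together with 33.9% over-reacted product and 22% of its starting material left at 40.0 h, so its kept share reads 0.565.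

The numbers of this flask are made up; the run is a simulation.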